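**Retrosynthetic overview**

1. Target 32 ⇐ global desilylation ⇐ inversion of the aroyl-bearing cyclohexene carbon C6'' by kinetic protonation ⇐ exo Diels–Alder adduct 29 ⇐ chalcone 28 + dienyl chromanedione 25 (cyclohexene ring formed last).
2. 25 ⇐ Stille coupling ⇐ iodo-chromanedione 22 ⇐ closure of ring C through the C2–C3 bond: copper hydride-catalysed asymmetric reductive Claisen-type cyclisation of the achiral dienone carbonate 20, which also sets C3 and creates the prenyl group.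
3. Enabling feature: C3 is both the α-carbon of the C4 aryl ketone and the carrier of the prenyl CH2, so a C3=CH–CH=CMe2 dienone is a latent prenyl enolate; ring A joins this C3 to the O1-bound carbonate carbon C2 through the four-atom tether C4–C4a–C8a–O1, so C2–C3 bond formation closes the six-membered lactone ring C.
4. 20 ⇐ phenol 19 ⇐ aldol condensation of deoxybenzoin 13 with 3-methylbut-2-enal; 13 ⇐ aldehyde 5 + benzylic chloride 10; 28 ⇐ acetophenone 27 + aldehyde 7.
5. Ring order: ring A and the three resorcinol rings are bought; ring C in step 13; the cyclohexene ring in step 18.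

Key step: step 13

Remarks on the chemistry:
- The target SMILES places the ring A substituent, the aroyl group and the aryl group of the cyclohexene all cis (1''S,5''R,6''R). The route therefore makes the trans,trans (exo) adduct and then inverts the aroyl-bearing carbon.
- In step 13 whichever ligand antipode delivers (3S)-22 is taken, as judged from a first run. The ligand antipode in step 18 is written for one sense of induction. If a first run shows the opposite sense, the mirror-image ligand is to be used.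
- TBS = tert-butyldimethylsilyl, TBSO = tert-butyldimethylsilyloxy. Chromane numbering is used for the bicyclic core. In the cyclohexene, C1'' bears ring A, C3'' the methyl group, C5'' the aryl group and C6'' the aroyl group.

**Route**

Step 1
Reactants: 1 2,4,6-trihydroxybenzaldehyde
Product: 2 4-(TBSO)-2,6-dihydroxybenzaldehyde
Conditions: TBSCl (1.0 equiv), imidazole, DMF, 0 °C
Reagents that add atoms: tert-butyldimethylsilyl chloride, CC(C)(C)[Si](C)(C)Cl
Why: The 4-hydroxyl is the most acidic one and the only one not tied up in a hydrogen bond to the formyl group, so one equivalent of silyl chloride should silylate it selectively (phenol silylation).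

Step 2
Reactants: 2 4-(TBSO)-2,6-dihydroxybenzaldehyde
Product: 3 4-(TBSO)-2-hydroxy-6-(methoxymethoxy)benzaldehyde
Conditions: MOMCl (1.1 equiv), iPr2NEt, CH2Cl2, 0 °C
Reagents that add atoms: chloromethyl methyl ether, COCCl
Why: After one ortho-hydroxyl is alkylated the other is locked in a strong hydrogen bond to the aldehyde, so the O-alkylation should stop at the mono-MOM ether, which marks the future O1.

Step 3
Reactants: 3 4-(TBSO)-2-hydroxy-6-(methoxymethoxy)benzaldehyde
Product: 4 4-(TBSO)-2-hydroxy-3-iodo-6-(methoxymethoxy)benzaldehyde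
Conditions: N-iodosuccinimide (1.05 equiv), CH2Cl2, 0 °C, dark
Reagents that add atoms: N-iodosuccinimide, O=C1CCC(=O)N1I
Why: Electrophilic aromatic iodination should go ortho to the free chelated phenol (between OH and OTBS), the usual site for 2-hydroxy-4,6-dialkoxyaryl carbonyl compounds, which places the handle on the future C6.

Step 4
Reactants: 4 4-(TBSO)-2-hydroxy-3-iodo-6-(methoxymethoxy)benzaldehyde
Product: 5 2,4-bis(TBSO)-3-iodo-6-(methoxymethoxy)benzaldehyde
Conditions: TBSOTf, 2,6-lutidine, CH2Cl2, −20 °C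
Reagents that add atoms: tert-butyldimethylsilyl trifluoromethanesulfonate, CC(C)(C)[Si](C)(C)OS(=O)(=O)C(F)(F)F
Why: The silyl triflate should silylate the hindered, hydrogen-bonded phenol flanked by iodine and the formyl group, while the hindered base keeps the MOM ether intact (phenol silylation).

Step 5
Reactants: 6 2,4-dihydroxybenzaldehyde
Product: 7 2,4-bis(TBSO)benzaldehyde
Conditions: TBSCl (2.3 equiv), imidazole, DMF, rt
Reagents that add atoms: tert-butyldimethylsilyl chloride, CC(C)(C)[Si](C)(C)Cl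
Why: Exhaustive silylation of both phenols is routine and gives the protected resorcinol aldehyde used for two fragments.

Step 6
Reactants: 7 2,4-bis(TBSO)benzaldehyde
Product: 8 [2,4-bis(TBSO)phenyl]methanol
Conditions: NaBH4, THF/EtOH, 0 °C, short reaction time
Reagents that add atoms: none
Why: Borohydride reduction of the aldehyde is fast at 0 °C, and a prompt neutral work-up should prevent migration of the ortho silyl group to the benzylic oxygen.

Step 7
Reactants: 8 [2,4-bis(TBSO)phenyl]methanol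
Product: 10 1-(chloromethyl)-2,4-bis(TBSO)benzene, via benzylic mesylate 9 (not isolated)
Conditions: MsCl, Et3N, CH2Cl2, 0 °C to rt
Reagents that add atoms: methanesulfonyl chloride (supplies the chlorine), CS(=O)(=O)Cl
Why: The mesylate of this electron-rich benzylic alcohol should be displaced in the flask by the chloride of the ammonium salt formed alongside it (sulfonylation, then nucleophilic substitution).

Step 8
Reactants: 10 1-(chloromethyl)-2,4-bis(TBSO)benzene; 5 2,4-bis(TBSO)-3-iodo-6-(methoxymethoxy)benzaldehyde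
Product: 12 rac-1-[2,4-bis(TBSO)-3-iodo-6-(methoxymethoxy)phenyl]-2-[2,4-bis(TBSO)phenyl]ethanol, via benzylic zinc chloride 11 (not isolated)
Conditions: Mg, ZnCl2, LiCl, THF, rt; then 5, 0 °C to rt
Reagents that add atoms: none
Why: Magnesium insertion in the presence of ZnCl2 and LiCl gives a benzylic zinc reagent that should add 1,2 to the aldehyde under MgCl2 activation without touching the aryl iodide or the silyl ethers (organozinc carbonyl addition); the racemic carbinol centre is erased in step 9.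

Step 9
Reactants: 12 rac-1-[2,4-bis(TBSO)-3-iodo-6-(methoxymethoxy)phenyl]-2-[2,4-bis(TBSO)phenyl]ethanol
Product: 13 1-[2,4-bis(TBSO)-3-iodo-6-(methoxymethoxy)phenyl]-2-[2,4-bis(TBSO)phenyl]ethanone
Conditions: Dess–Martin periodinane, CH2Cl2, rt
Reagents that add atoms: none
Why: Dess–Martin oxidation converts the hindered benzylic alcohol into the deoxybenzoin under neutral conditions that spare silyl ethers, acetal and iodide.

Step 10
Reactants: 13 1-[2,4-bis(TBSO)-3-iodo-6-(methoxymethoxy)phenyl]-2-[2,4-bis(TBSO)phenyl]ethanone; 14 3-methylbut-2-enal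
Product: 17 (2E)-1-[2,4-bis(TBSO)-3-iodo-6-(methoxymethoxy)phenyl]-2-[2,4-bis(TBSO)phenyl]-5-methylhexa-2,4-dien-1-one, via lithium aldolate 15 (not isolated), via allylic mesylate 16 (not isolated)
Conditions: LiN(SiMe3)2, THF, −78 °C; 14; MsCl, −78 to 0 °C; Et3N, rt
Reagents that add atoms: none
Why: 1,2-Addition of the lithium enolate of the benzylic ketone to the enal, mesylation and E1cB elimination should give the cross-conjugated dienone (aldol condensation), the more stable E isomer with the aroyl group trans to the vinyl group being expected.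

Step 11
Reactants: 17 (2E)-1-[2,4-bis(TBSO)-3-iodo-6-(methoxymethoxy)phenyl]-2-[2,4-bis(TBSO)phenyl]-5-methylhexa-2,4-dien-1-one
Product: 19 (2E)-1-[2,4-bis(TBSO)-6-hydroxy-3-iodophenyl]-2-[2,4-bis(TBSO)phenyl]-5-methylhexa-2,4-dien-1-one, via aryl trimethylsilyl ether 18 (not isolated)
Conditions: TMSOTf, 2,2'-bipyridyl, CH2Cl2, 0 °C; then H2O
Reagents that add atoms: none
Why: The silyl triflate–bipyridyl pair converts aromatic MOM ethers into aryl trimethylsilyl ethers under non-acidic conditions and water then frees the phenol, so the TBS ethers, the dienone and the iodide should survive (mild acetal cleavage).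

Step 12
Reactants: 19 (2E)-1-[2,4-bis(TBSO)-6-hydroxy-3-iodophenyl]-2-[2,4-bis(TBSO)phenyl]-5-methylhexa-2,4-dien-1-one
Product: 20 2-{(2E)-2-[2,4-bis(TBSO)phenyl]-5-methylhexa-2,4-dienoyl}-3,5-bis(TBSO)-4-iodophenyl pentafluorophenyl carbonate
Conditions: (C6F5O)2CO, 4-methylmorpholine (cat.), CH2Cl2, 0 °C
Reagents that add atoms: bis(pentafluorophenyl) carbonate, O=C(Oc1c(F)c(F)c(F)c(F)c1F)Oc1c(F)c(F)c(F)c(F)c1F
Why: Acyl transfer from the active carbonate to the phenol (transcarbonation) under weakly basic, cold conditions should outrun oxa-Michael closure and installs the C2 carbon on O1 with a leaving group better than the ring A phenoxide.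

Step 13
Reactants: 20 2-{(2E)-2-[2,4-bis(TBSO)phenyl]-5-methylhexa-2,4-dienoyl}-3,5-bis(TBSO)-4-iodophenyl pentafluorophenyl carbonate
Product: 22 (3S)-3-[2,4-bis(TBSO)phenyl]-5,7-bis(TBSO)-6-iodo-3-(3-methylbut-2-enyl)chromane-2,4-dione, via copper enolate 21 (not isolated)
Conditions: Cu(OAc)2 (5 mol %), SEGPHOS (5.5 mol %) of the appropriate hand, (HMe2Si)2O, THF, 0 °C to rt
Reagents that add atoms: none
Why: Proposed new method: the bisphosphine-bound copper hydride formed from Cu(OAc)2 and the silane delivers hydride to the CH next to C3 of the cross-conjugated dienone (1,4-hydrocupration), which turns that carbon into the prenyl CH2 and gives copper enolate 21, whose carbon C3 attacks the O1-bound pentafluorophenyl carbonate carbonyl at the end of the C4–C4a–C8a–O1 tether; collapse of the tetrahedral intermediate expels pentafluorophenoxide, and the silane returns the copper phenoxide to copper hydride. The closest known reaction type is the copper hydride-catalysed enantioselective reductive aldol cyclisation (conjugate hydride addition, then capture of the chiral copper enolate by a tethered carbonyl group), extended here from a ketone to an activated carbonate as terminating electrophile, that is, a reductive Claisen–Dieckmann cyclisation. Ring C closes by formation of the C2–C3 bond in a 6-(enolendo)-exo-trig mode. The only new stereocentre, quaternary C3, is under catalyst control: the two ortho substituents twist ring A out of the enolate plane, so the carbonate can reach only the enolate face it lies over, and the SEGPHOS-bound copper, bridging enolate oxygen and carbonate carbonyl in a closed transition state, should select one twist sense and with it one face of C3. The step needs 1,4- over 1,6- and 1,2-hydride delivery (secured by the fully substituted dimethyl terminus and by the twisted, di-ortho-substituted aryl ketone), C- over O-acylation (soft copper enolate, perpendicular ring A) and ring closure over silyl trapping of the enolate (six-membered attack on a highly activated carbonate whose leaving group is a weaker base than the ring A phenoxide, so the lactone cannot re-open); the aryl iodide is expected to be tolerated.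

Step 14
Reactants: 23 2-methylbut-1-en-3-yne
Product: 24 tributyl[(1E)-3-methylbuta-1,3-dienyl]stannane
Conditions: Bu3SnH, Pd(PPh3)2Cl2 (1 mol %), THF, 0 °C
Reagents that add atoms: tributyltin hydride, CCCC[SnH](CCCC)CCCC
Why: Palladium-catalysed syn-hydrostannation of the terminal alkyne should place tin at the terminus and give the E-dienylstannane, with any internal regioisomer removed by chromatography.

Step 15
Reactants: 22 (3S)-3-[2,4-bis(TBSO)phenyl]-5,7-bis(TBSO)-6-iodo-3-(3-methylbut-2-enyl)chromane-2,4-dione; 24 tributyl[(1E)-3-methylbuta-1,3-dienyl]stannane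
Product: 25 (3S)-3-[2,4-bis(TBSO)phenyl]-5,7-bis(TBSO)-6-[(1E)-3-methylbuta-1,3-dienyl]-3-(3-methylbut-2-enyl)chromane-2,4-dione
Conditions: Pd2(dba)3 (cat.), AsPh3, CuI (cat.), DMF, 45 °C
Reagents that add atoms: none
Why: Copper-assisted Stille coupling of the aryl iodide runs without base or fluoride, so it should install the diene with retention of E geometry while sparing the lactone, the silyl ethers and the C3 stereocentre.

Step 16
Reactants: 26 1-(2,4-dihydroxyphenyl)ethanone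
Product: 27 1-[4-(TBSO)-2-hydroxyphenyl]ethanone
Conditions: TBSCl (1.05 equiv), imidazole, CH2Cl2, 0 °C
Reagents that add atoms: tert-butyldimethylsilyl chloride, CC(C)(C)[Si](C)(C)Cl
Why: Only the non-chelated 4-hydroxyl should be silylated, which leaves the ketone-bound 2-hydroxyl free for boron binding in step 18 (selective phenol silylation).

Step 17
Reactants: 27 1-[4-(TBSO)-2-hydroxyphenyl]ethanone; 7 2,4-bis(TBSO)benzaldehyde
Product: 28 (2E)-3-[2,4-bis(TBSO)phenyl]-1-[4-(TBSO)-2-hydroxyphenyl]prop-2-en-1-one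
Conditions: LiN(SiMe3)2 (3 equiv), THF, −78 °C to rt
Reagents that add atoms: none
Why: Claisen–Schmidt condensation through the lithium dianion of the 2-hydroxyacetophenone (aldol addition, then E1cB loss of hydroxide) should give the E-chalcone without the hydroxide bases that cleave aryl silyl ethers.

Step 18
Reactants: 25 (3S)-3-[2,4-bis(TBSO)phenyl]-5,7-bis(TBSO)-6-[(1E)-3-methylbuta-1,3-dienyl]-3-(3-methylbut-2-enyl)chromane-2,4-dione; 28 (2E)-3-[2,4-bis(TBSO)phenyl]-1-[4-(TBSO)-2-hydroxyphenyl]prop-2-en-1-one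
Product: 29 (3S)-3-[2,4-bis(TBSO)phenyl]-5,7-bis(TBSO)-6-{(1S,5R,6S)-5-[2,4-bis(TBSO)phenyl]-6-[4-(TBSO)-2-hydroxybenzoyl]-3-methylcyclohex-2-en-1-yl}-3-(3-methylbut-2-enyl)chromane-2,4-dione
Conditions: B(OPh)3, (R)-VANOL (1.2 equiv each), 4 Å MS, PhCF3, rt
Reagents that add atoms: none
Why: The 2-hydroxychalcone binds the VANOL borate through phenoxide and carbonyl oxygen and the chiral complex undergoes [4+2] cycloaddition with the diene (boron-templated asymmetric Diels–Alder reaction of 2'-hydroxychalcones), with regiochemistry from the ortho and para rules, C1'' and C5'' from catalyst-controlled facial selection, the trans C5''/C6'' relation from the E dienophile, and the exo (trans,trans) isomer separated and carried on.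

Step 19
Reactants: 29 (3S)-3-[2,4-bis(TBSO)phenyl]-5,7-bis(TBSO)-6-{(1S,5R,6S)-5-[2,4-bis(TBSO)phenyl]-6-[4-(TBSO)-2-hydroxybenzoyl]-3-methylcyclohex-2-en-1-yl}-3-(3-methylbut-2-enyl)chromane-2,4-dione
Product: 31 (3S)-3-[2,4-bis(TBSO)phenyl]-5,7-bis(TBSO)-6-{(1S,5R,6R)-5-[2,4-bis(TBSO)phenyl]-6-[4-(TBSO)-2-hydroxybenzoyl]-3-methylcyclohex-2-en-1-yl}-3-(3-methylbut-2-enyl)chromane-2,4-dione, via dipotassium enolate 30 (not isolated)
Conditions: KN(SiMe3)2 (3 equiv), THF, −78 °C; then AcOH in THF, −78 °C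
Reagents that add atoms: none
Why: Deprotonation of the phenol and of the only enolisable carbon gives an exocyclic enolate whose two flanking aryl groups sit on the same ring face, and irreversible cold protonation from the open opposite face should place the aroyl group cis to both (kinetic protonation under substrate control), inverting C6'' while the non-enolisable chromanedione is left alone.

Step 20
Reactants: 31 (3S)-3-[2,4-bis(TBSO)phenyl]-5,7-bis(TBSO)-6-{(1S,5R,6R)-5-[2,4-bis(TBSO)phenyl]-6-[4-(TBSO)-2-hydroxybenzoyl]-3-methylcyclohex-2-en-1-yl}-3-(3-methylbut-2-enyl)chromane-2,4-dione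
Product: 32 (3S)-3-(2,4-dihydroxyphenyl)-6-[(1S,5R,6R)-6-(2,4-dihydroxybenzoyl)-5-(2,4-dihydroxyphenyl)-3-methylcyclohex-2-en-1-yl]-5,7-dihydroxy-3-(3-methylbut-2-enyl)chromane-2,4-dione
Conditions: HF·pyridine, pyridine, THF, 0 °C to rt
Reagents that add atoms: none
Why: Pyridine-buffered HF should cleave the seven aryl silyl ethers without base or strong acid, so the lactone, the two alkenes and the epimerisable C6'' centre are not endangered (fluoride desilylation).

**Compound list**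

1 | 2,4,6-trihydroxybenzaldehyde | O=Cc1c(O)cc(O)cc1O | starting material
2 | 4-(TBSO)-2,6-dihydroxybenzaldehyde | O=Cc1c(O)cc(O[Si](C)(C)C(C)(C)C)cc1O | intermediate
3 | 4-(TBSO)-2-hydroxy-6-(methoxymethoxy)benzaldehyde | O=Cc1c(O)cc(O[Si](C)(C)C(C)(C)C)cc1OCOC | intermediate
4 | 4-(TBSO)-2-hydroxy-3-iodo-6-(methoxymethoxy)benzaldehyde | O=Cc1c(O)c(I)c(O[Si](C)(C)C(C)(C)C)cc1OCOC | intermediate
5 | 2,4-bis(TBSO)-3-iodo-6-(methoxymethoxy)benzaldehyde | O=Cc1c(O[Si](C)(C)C(C)(C)C)c(I)c(O[Si](C)(C)C(C)(C)C)cc1OCOC | intermediate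
6 | 2,4-dihydroxybenzaldehyde | O=Cc1ccc(O)cc1O | starting material
7 | 2,4-bis(TBSO)benzaldehyde | O=Cc1ccc(O[Si](C)(C)C(C)(C)C)cc1O[Si](C)(C)C(C)(C)C | intermediate
8 | [2,4-bis(TBSO)phenyl]methanol | OCc1ccc(O[Si](C)(C)C(C)(C)C)cc1O[Si](C)(C)C(C)(C)C | intermediate
9 | 2,4-bis(TBSO)benzyl methanesulfonate (formed in situ) | CS(=O)(=O)OCc1ccc(O[Si](C)(C)C(C)(C)C)cc1O[Si](C)(C)C(C)(C)C | intermediate
10 | 1-(chloromethyl)-2,4-bis(TBSO)benzene | ClCc1ccc(O[Si](C)(C)C(C)(C)C)cc1O[Si](C)(C)C(C)(C)C | intermediate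
11 | [2,4-bis(TBSO)benzyl]zinc chloride (formed in situ) | Cl[Zn]Cc1ccc(O[Si](C)(C)C(C)(C)C)cc1O[Si](C)(C)C(C)(C)C | intermediate
12 | rac-1-[2,4-bis(TBSO)-3-iodo-6-(methoxymethoxy)phenyl]-2-[2,4-bis(TBSO)phenyl]ethanol | OC(Cc1ccc(O[Si](C)(C)C(C)(C)C)cc1O[Si](C)(C)C(C)(C)C)c1c(O[Si](C)(C)C(C)(C)C)c(I)c(O[Si](C)(C)C(C)(C)C)cc1OCOC | intermediate
13 | 1-[2,4-bis(TBSO)-3-iodo-6-(methoxymethoxy)phenyl]-2-[2,4-bis(TBSO)phenyl]ethanone | O=C(Cc1ccc(O[Si](C)(C)C(C)(C)C)cc1O[Si](C)(C)C(C)(C)C)c1c(O[Si](C)(C)C(C)(C)C)c(I)c(O[Si](C)(C)C(C)(C)C)cc1OCOC | intermediate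
14 | 3-methylbut-2-enal | CC(C)=CC=O | starting material
15 | lithium aldolate from 13 and 14 (formed in situ) | [Li]OC(C=C(C)C)C(c1ccc(O[Si](C)(C)C(C)(C)C)cc1O[Si](C)(C)C(C)(C)C)C(=O)c1c(O[Si](C)(C)C(C)(C)C)c(I)c(O[Si](C)(C)C(C)(C)C)cc1OCOC | intermediate
16 | allylic mesylate of the aldol (formed in situ) | CS(=O)(=O)OC(C=C(C)C)C(c1ccc(O[Si](C)(C)C(C)(C)C)cc1O[Si](C)(C)C(C)(C)C)C(=O)c1c(O[Si](C)(C)C(C)(C)C)c(I)c(O[Si](C)(C)C(C)(C)C)cc1OCOC | intermediate
17 | (2E)-1-[2,4-bis(TBSO)-3-iodo-6-(methoxymethoxy)phenyl]-2-[2,4-bis(TBSO)phenyl]-5-methylhexa-2,4-dien-1-one | O=C(c1c(O[Si](C)(C)C(C)(C)C)c(I)c(O[Si](C)(C)C(C)(C)C)cc1OCOC)/C(c1ccc(O[Si](C)(C)C(C)(C)C)cc1O[Si](C)(C)C(C)(C)C)=C/C=C(C)C | intermediate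
18 | aryl trimethylsilyl ether of 19 (formed in situ) | O=C(c1c(O[Si](C)(C)C(C)(C)C)c(I)c(O[Si](C)(C)C(C)(C)C)cc1O[Si](C)(C)C)/C(c1ccc(O[Si](C)(C)C(C)(C)C)cc1O[Si](C)(C)C(C)(C)C)=C/C=C(C)C | intermediate
19 | (2E)-1-[2,4-bis(TBSO)-6-hydroxy-3-iodophenyl]-2-[2,4-bis(TBSO)phenyl]-5-methylhexa-2,4-dien-1-one | O=C(c1c(O[Si](C)(C)C(C)(C)C)c(I)c(O[Si](C)(C)C(C)(C)C)cc1O)/C(c1ccc(O[Si](C)(C)C(C)(C)C)cc1O[Si](C)(C)C(C)(C)C)=C/C=C(C)C | intermediate
20 | 2-{(2E)-2-[2,4-bis(TBSO)phenyl]-5-methylhexa-2,4-dienoyl}-3,5-bis(TBSO)-4-iodophenyl pentafluorophenyl carbonate | O=C(c1c(O[Si](C)(C)C(C)(C)C)c(I)c(O[Si](C)(C)C(C)(C)C)cc1OC(=O)Oc1c(F)c(F)c(F)c(F)c1F)/C(c1ccc(O[Si](C)(C)C(C)(C)C)cc1O[Si](C)(C)C(C)(C)C)=C/C=C(C)C | intermediate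
21 | copper enolate from 20 (ligand omitted; formed in situ) | [Cu]OC(=C(CC=C(C)C)c1ccc(O[Si](C)(C)C(C)(C)C)cc1O[Si](C)(C)C(C)(C)C)c1c(O[Si](C)(C)C(C)(C)C)c(I)c(O[Si](C)(C)C(C)(C)C)cc1OC(=O)Oc1c(F)c(F)c(F)c(F)c1F | intermediate
22 | (3S)-3-[2,4-bis(TBSO)phenyl]-5,7-bis(TBSO)-6-iodo-3-(3-methylbut-2-enyl)chromane-2,4-dione | CC(C)=CC[C@@]1(c2ccc(O[Si](C)(C)C(C)(C)C)cc2O[Si](C)(C)C(C)(C)C)C(=O)Oc2cc(O[Si](C)(C)C(C)(C)C)c(I)c(O[Si](C)(C)C(C)(C)C)c2C1=O | intermediate
23 | 2-methylbut-1-en-3-yne | C=C(C)C#C | starting material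
24 | tributyl[(1E)-3-methylbuta-1,3-dienyl]stannane | CCCC[Sn](CCCC)(CCCC)/C=C/C(C)=C | intermediate
25 | (3S)-3-[2,4-bis(TBSO)phenyl]-5,7-bis(TBSO)-6-[(1E)-3-methylbuta-1,3-dienyl]-3-(3-methylbut-2-enyl)chromane-2,4-dione | CC(C)=CC[C@@]1(c2ccc(O[Si](C)(C)C(C)(C)C)cc2O[Si](C)(C)C(C)(C)C)C(=O)Oc2cc(O[Si](C)(C)C(C)(C)C)c(/C=C/C(C)=C)c(O[Si](C)(C)C(C)(C)C)c2C1=O | intermediate
26 | 1-(2,4-dihydroxyphenyl)ethanone | CC(=O)c1ccc(O)cc1O | starting material
27 | 1-[4-(TBSO)-2-hydroxyphenyl]ethanone | CC(=O)c1ccc(O[Si](C)(C)C(C)(C)C)cc1O | intermediate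
28 | (2E)-3-[2,4-bis(TBSO)phenyl]-1-[4-(TBSO)-2-hydroxyphenyl]prop-2-en-1-one | O=C(/C=C/c1ccc(O[Si](C)(C)C(C)(C)C)cc1O[Si](C)(C)C(C)(C)C)c1ccc(O[Si](C)(C)C(C)(C)C)cc1O | intermediate
29 | (3S)-3-[2,4-bis(TBSO)phenyl]-5,7-bis(TBSO)-6-{(1S,5R,6S)-5-[2,4-bis(TBSO)phenyl]-6-[4-(TBSO)-2-hydroxybenzoyl]-3-methylcyclohex-2-en-1-yl}-3-(3-methylbut-2-enyl)chromane-2,4-dione (exo adduct) | CC(C)=CC[C@@]1(c2ccc(O[Si](C)(C)C(C)(C)C)cc2O[Si](C)(C)C(C)(C)C)C(=O)Oc2cc(O[Si](C)(C)C(C)(C)C)c([C@H]3C=C(C)C[C@@H](c4ccc(O[Si](C)(C)C(C)(C)C)cc4O[Si](C)(C)C(C)(C)C)[C@@H]3C(=O)c3ccc(O[Si](C)(C)C(C)(C)C)cc3O)c(O[Si](C)(C)C(C)(C)C)c2C1=O | intermediate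
30 | dipotassium phenoxide enolate of 29 (formed in situ) | CC(C)=CC[C@@]1(c2ccc(O[Si](C)(C)C(C)(C)C)cc2O[Si](C)(C)C(C)(C)C)C(=O)Oc2cc(O[Si](C)(C)C(C)(C)C)c([C@H]3C=C(C)C[C@@H](c4ccc(O[Si](C)(C)C(C)(C)C)cc4O[Si](C)(C)C(C)(C)C)C3=C([O-])c3ccc(O[Si](C)(C)C(C)(C)C)cc3[O-])c(O[Si](C)(C)C(C)(C)C)c2C1=O.[K+].[K+] | intermediate
31 | (3S)-3-[2,4-bis(TBSO)phenyl]-5,7-bis(TBSO)-6-{(1S,5R,6R)-5-[2,4-bis(TBSO)phenyl]-6-[4-(TBSO)-2-hydroxybenzoyl]-3-methylcyclohex-2-en-1-yl}-3-(3-methylbut-2-enyl)chromane-2,4-dione (all-cis) | CC(C)=CC[C@@]1(c2ccc(O[Si](C)(C)C(C)(C)C)cc2O[Si](C)(C)C(C)(C)C)C(=O)Oc2cc(O[Si](C)(C)C(C)(C)C)c([C@H]3C=C(C)C[C@@H](c4ccc(O[Si](C)(C)C(C)(C)C)cc4O[Si](C)(C)C(C)(C)C)[C@H]3C(=O)c3ccc(O[Si](C)(C)C(C)(C)C)cc3O)c(O[Si](C)(C)C(C)(C)C)c2C1=O | intermediate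
32 | (3S)-3-(2,4-dihydroxyphenyl)-6-[(1S,5R,6R)-6-(2,4-dihydroxybenzoyl)-5-(2,4-dihydroxyphenyl)-3-methylcyclohex-2-en-1-yl]-5,7-dihydroxy-3-(3-methylbut-2-enyl)chromane-2,4-dione | CC(C)=CC[C@@]1(c2ccc(O)cc2O)C(=O)Oc2cc(O)c([C@H]3C=C(C)C[C@@H](c4ccc(O)cc4O)[C@H]3C(=O)c3ccc(O)cc3O)c(O)c2C1=O | target

**Step count and risks**

Total step count: 20. Longest linear sequence: 14 (steps 1–4, 8–13, 15, 18–20).

Steps most likely to fail:

Step 13 (proposed new method). The copper enolate may be silylated or protonated before it reaches the carbonate, hydride may be delivered to the carbonyl or to the far end of the dienone, or facial discrimination at C3 may be poor. The fallback uses known chemistry, sets out from 13 and comes back at 22. C-Alkylation of 13 with 1-bromo-3-methylbut-2-ene (KOtBu, THF, 0 °C) should give rac-1-[2,4-bis(TBSO)-3-iodo-6-(methoxymethoxy)phenyl]-2-[2,4-bis(TBSO)phenyl]-5-methylhex-4-en-1-one F1. Acid-catalysed acetal exchange (HCl cat., MeOH/THF, 0 °C) should free rac-1-[2,4-bis(TBSO)-6-hydroxy-3-iodophenyl]-2-[2,4-bis(TBSO)phenyl]-5-methylhex-4-en-1-one F2. Transcarbonation with (C6F5O)2CO as in step 12 should give rac-2-{2-[2,4-bis(TBSO)phenyl]-5-methylhex-4-enoyl}-3,5-bis(TBSO)-4-iodophenyl pentafluorophenyl carbonate F3. Base-mediated Dieckmann-type closure of the potassium enolate onto the carbonate (KN(SiMe3)2, THF, −78 °C) should give racemic 3-[2,4-bis(TBSO)phenyl]-5,7-bis(TBSO)-6-iodo-3-(3-methylbut-2-enyl)chromane-2,4-dione F4. Preparative chromatography on a chiral stationary phase would then deliver 22 and set aside its (3R)-enantiomer F5.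

Step 18. The exo preference may be low, the di-ortho-silyloxy diene may react sluggishly, or the borate may be mismatched with the remote C3 centre. The fallback sets out from 25 and 28 and comes back at 29. It gives up reagent control: the cycloaddition is run with Ag nanoparticles on SiO2 (from AgBF4 and Bu4NBH4, CH2Cl2, 50 °C), an achiral electron-transfer catalyst known for 2'-hydroxychalcone cycloadditions. Because C3 is already enantiopure, all isomers formed are diastereomers, and 29 would be isolated by preparative HPLC. No compound outside the list is made (F0).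

Step 19. Enolisation of the hindered ketone may be incomplete, protonation may occur on the wrong face, or the amide base may attack the lactone. The fallback sets out from 29 and comes back at 32. It replaces strong-base enolisation by soft enolisation: TBSOTf (excess) and Et3N in CH2Cl2 at 0 °C to rt should silylate the phenol and convert the ketone into its silyl enol ether, giving the isolable (3S)-3-[2,4-bis(TBSO)phenyl]-5,7-bis(TBSO)-6-{(1S,5S)-5-[2,4-bis(TBSO)phenyl]-6-{[2,4-bis(TBSO)phenyl](TBSO)methylidene}-3-methylcyclohex-2-en-1-yl}-3-(3-methylbut-2-enyl)chromane-2,4-dione F6. In the HF·pyridine treatment of step 20, protodesilylation of the enol ether is itself a kinetic protonation on the open ring face, so F6 would go directly to 32.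

**Further compounds**

F1 | step 13 | rac-1-[2,4-bis(TBSO)-3-iodo-6-(methoxymethoxy)phenyl]-2-[2,4-bis(TBSO)phenyl]-5-methylhex-4-en-1-one | CC(C)=CCC(c1ccc(O[Si](C)(C)C(C)(C)C)cc1O[Si](C)(C)C(C)(C)C)C(=O)c1c(O[Si](C)(C)C(C)(C)C)c(I)c(O[Si](C)(C)C(C)(C)C)cc1OCOC
F2 | step 13 | rac-1-[2,4-bis(TBSO)-6-hydroxy-3-iodophenyl]-2-[2,4-bis(TBSO)phenyl]-5-methylhex-4-en-1-one | CC(C)=CCC(c1ccc(O[Si](C)(C)C(C)(C)C)cc1O[Si](C)(C)C(C)(C)C)C(=O)c1c(O[Si](C)(C)C(C)(C)C)c(I)c(O[Si](C)(C)C(C)(C)C)cc1O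
F3 | step 13 | rac-2-{2-[2,4-bis(TBSO)phenyl]-5-methylhex-4-enoyl}-3,5-bis(TBSO)-4-iodophenyl pentafluorophenyl carbonate | CC(C)=CCC(c1ccc(O[Si](C)(C)C(C)(C)C)cc1O[Si](C)(C)C(C)(C)C)C(=O)c1c(O[Si](C)(C)C(C)(C)C)c(I)c(O[Si](C)(C)C(C)(C)C)cc1OC(=O)Oc1c(F)c(F)c(F)c(F)c1F
F4 | step 13 | racemic 3-[2,4-bis(TBSO)phenyl]-5,7-bis(TBSO)-6-iodo-3-(3-methylbut-2-enyl)chromane-2,4-dione | CC(C)=CCC1(c2ccc(O[Si](C)(C)C(C)(C)C)cc2O[Si](C)(C)C(C)(C)C)C(=O)Oc2cc(O[Si](C)(C)C(C)(C)C)c(I)c(O[Si](C)(C)C(C)(C)C)c2C1=O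
F5 | step 13 | (3R)-3-[2,4-bis(TBSO)phenyl]-5,7-bis(TBSO)-6-iodo-3-(3-methylbut-2-enyl)chromane-2,4-dione | CC(C)=CC[C@]1(c2ccc(O[Si](C)(C)C(C)(C)C)cc2O[Si](C)(C)C(C)(C)C)C(=O)Oc2cc(O[Si](C)(C)C(C)(C)C)c(I)c(O[Si](C)(C)C(C)(C)C)c2C1=O
F0 | step 18 | none | none
F6 | step 19 | (3S)-3-[2,4-bis(TBSO)phenyl]-5,7-bis(TBSO)-6-{(1S,5S)-5-[2,4-bis(TBSO)phenyl]-6-{[2,4-bis(TBSO)phenyl](TBSO)methylidene}-3-methylcyclohex-2-en-1-yl}-3-(3-methylbut-2-enyl)chromane-2,4-dione | CC(C)=CC[C@@]1(c2ccc(O[Si](C)(C)C(C)(C)C)cc2O[Si](C)(C)C(C)(C)C)C(=O)Oc2cc(O[Si](C)(C)C(C)(C)C)c([C@H]3C=C(C)C[C@@H](c4ccc(O[Si](C)(C)C(C)(C)C)cc4O[Si](C)(C)C(C)(C)C)C3=C(O[Si](C)(C)C(C)(C)C)c3ccc(O[Si](C)(C)C(C)(C)C)cc3O[Si](C)(C)C(C)(C)C)c(O[Si](C)(C)C(C)(C)C)c2C1=O
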